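## Structural features

The target, C24H14O11, is a phlorotannin of the fucofuroeckol type: four benzene rings, all oxygenated in the phloroglucinol manner, linked and fused through oxygen. Ring A (3,5-dihydroxyphenyl) is joined to ring B by a diaryl ether, rings B and D share the two oxygens of a dibenzo-1,4-dioxin (ring C), and rings D and F are joined by a biaryl bond and one oxygen into a dibenzofuran (ring E). There is no stereocentre, so the whole problem is one of regiochemistry. Ring B carries five oxygens on adjacent carbons and one C–H: going round from the C–H there are a free hydroxyl, the ring A ether oxygen, a dioxin oxygen (para to the C–H), the second dioxin oxygen and the second free hydroxyl. Ring D bears a free hydroxyl, a C–H, the furan oxygen, the biaryl carbon and the two dioxin oxygens, and its dioxin oxygen para to the furan oxygen is the one attached to the ring B carbon para to the C–H. The free heptaphenol is fragile, because rings B and D are hydroquinone- and pyrogallol-like and oxidise in air, so every hydroxyl is carried as an alkyl ether up to the last step. The real difficulties are to tell the five oxygens of ring B apart, to close ring C in the correct orientation, and to make the doubly ortho-substituted C–O and C–C bonds around ring D. The key step exploits the O5/CH pattern of ring B: four adjacent C–O carbons are those of a squarate ester, and the fifth C–O carbon and the C–H come from a 1-alkoxyvinyl group.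

## Logic of the disconnections

**22 to 21.** The seven phenolic O–H bonds are traced back to six O–methyl bonds and one O–ethyl bond. The free polyphenol is oxidation-prone and very polar, so this is the last operation. The gain is that every earlier intermediate is a neutral, chromatographable ether. The demand is a dealkylation that leaves all aryl–O–aryl bonds intact.

**21 to 20 to 19.** The ring D–ring F biaryl bond, which closes ring E, is cut back to a carboxyl group on ring D and a C–H bond of the aryl ether on the neighbouring oxygen; the acid comes from 19. The carbon concerned lies between two oxygens, and such benzoic acids lose CO2 readily. The formyl group is needed earlier anyway as activator and as director. The gain is that ring F arrives as a symmetrical aryl ether whose two ortho C–H bonds are equivalent, so no regiochemical question arises. The demand is that palladation by decarboxylation outruns simple protonation, and that the aldehyde oxidation spares the electron-rich rings.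

**19 to 17 and 18.** Two aryl C–O bonds are cut: the ring A ether on ring B and the ether that carries the future ring F on ring D. Both aryl groups are the same, so two molecules of 18 in one step serve both, and the two free hydroxyls of 17 need not be distinguished. The demand is a copper-mediated arylation that copes with one doubly ortho-substituted phenol and one hydrogen-bonded ortho-formyl phenol.

**17 to 16.** The ring C C–O bond from the ring B oxygen para to the C–H to the brominated ring D carbon is cut. With the first ether already in place, only this oxygen can reach the bromide through a six-membered ring; the other catechol oxygen would need a seven-membered ring. Ring size, not protecting groups, therefore sets the orientation of ring C. The demand is an intramolecular Ullmann coupling on a triol, run dilute and without oxygen.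

**16 to 15.** Three O–alkyl bonds are restored: the two isopropyl ethers on ring B and the methyl ether ortho to the formyl group on ring D. One Lewis acid removes all three, the isopropyl groups by their lability and the methyl group by chelation to the formyl group, while the other methyl and ethyl ethers stay. The gain is that exactly the three hydroxyls needed next are unveiled. The demand is temperature control. A benzyl ether could not be carried through this step, which is why the hydroxyl freed in the key step is capped as a methyl ether.

**15 to 9 and 13.** The other ring C C–O bond is cut, from the ring B oxygen meta to the C–H to the ring D carbon that carries fluorine. This is the most crowded ether of the molecule. It is made by SNAr, where the ortho formyl group and the ortho bromine activate and fluorine is the only possible leaving group, so the constitution is fixed. Here the mapping of 8 onto ring B is decided. The hydroquinone pattern has a local mirror plane through the C–H and the para carbon, so either of the two oxygens meta to the C–H can become the ring A ether or a dioxin oxygen. The one that is uniquely addressable (the former carbinol oxygen) is made a dioxin oxygen. The two isopropyl-bearing oxygens, which cannot be told apart chemically, are then sorted by ring size (step 8) and by being the last one left (step 9). The gain is a convergent union of two fragments of similar size. The demand is that a doubly ortho-substituted phenoxide attacks a doubly ortho-substituted fluoride.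

**13 to 12 to 10.** The C–Br and C–CHO bonds of ring D are cut. Both are made by electrophilic substitution directed by the two methoxy groups of 10. The demand is selectivity for the positions ortho to one methoxy and para to the other over the position between the two.

**9 to 8.** The O–methyl bond on the hydroxyl that the ring expansion sets free is cut. Methyl is chosen because it must survive the Lewis acid of step 7. The demand is only that the silyl ether stays.

**8 to 5 (key disconnection).** Ring B is opened at the bond between the carbon bearing the free hydroxyl (the former carbonyl carbon) and the C–H carbon. Retro-6π closure leads to 6, and retro-4π opening leads to 5. Five adjacent oxygenated carbons and one C–H equal a C4O4 squarate unit plus a C2O alkoxyvinyl unit. The gain is a hexasubstituted arene from two simple commercial materials, with its oxygens in four different states: free phenol, silyl ether, two isopropyl ethers and an ethyl ether. The demand is torquoselective ring opening and exclusion of air. Keeping the carbinol oxygen silylated replaces a selective mono-alkylation of an air-sensitive hydroquinone by an unambiguous alkylation of the only free phenol.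

**5 to 1 and 2.** The C–C bond between the carbinol carbon and the vinyl carbon and the O–Si bond are cut. Compound 1 is symmetrical, so the addition raises no regiochemical question. The demand is mono-addition at low temperature and a non-acidic finish, because the enol ether is acid-sensitive.

## Other disconnections considered

Alternative 1: The cut is the ring C aryl C–O bond from the ring B oxygen meta to the C–H to the ring D carbon next to the future biaryl carbon, together with the C–I bond on that neighbouring carbon.
- Forward step: in the 2-iodoaryl arenesulfonate A2, ring D already hangs on the other dioxin oxygen of ring B. Iodine–magnesium exchange and loss of the sulfonate would give a ring D aryne. The tethered magnesium phenoxide would add to it and close ring C, and an iodine quench of the resulting arylmagnesium would give A1.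
- In its favour: the most crowded aryl ether is formed intramolecularly, the tether decides the direction of addition to the aryne, and the iodide needed for ring F is planted in the same operation.
- Against it here: A2 presupposes a ring B on which ring A and ring D already sit on the correct neighbouring oxygens, which is exactly the differentiation that has to be delivered. It also needs a pentasubstituted ring D with iodide, sulfonate and benzyl ether in defined places. A magnesium phenoxide is a weak nucleophile and the aryne is electron-rich. After A1, four operations remain (debenzylation, O-arylation, cyclisation, dealkylation).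
- Comparison: on the crowded ether it is the better plan (intramolecular capture against the intermolecular SNAr of step 6). An iodide is also a more direct handle than the formyl group, which has to be oxidised in step 10 before the ring closure of step 11. On ring B it offers nothing, whereas the chosen key step builds that ring with its oxygens already told apart. Mechanistically it trades a neutral pericyclic cascade for cryogenic organomagnesium chemistry. It is expected to be longer once ring B and A2 are counted.

Alternative 2: The cut is two C–C bonds of ring A, so that ring A is grown on the ring B oxygen.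
- Forward step: diene A5 would add to the (E)-2-nitrovinyl ether A4 in a Diels–Alder reaction. Loss of nitrous acid and collapse of the silyl methyl ketal would aromatise the adduct to A3, the hexa-O-methyl ether of the target with one ring A hydroxyl free.
- In its favour: the regiochemistry follows from the polarity of diene and dienophile. No metal-mediated arylation of the doubly ortho-substituted ring B phenol is needed, and the cycloaddition is indifferent to the crowding at that oxygen; on this point it is the better plan.
- Against it here: A4 must be prepared from the fully assembled and most valuable intermediate. It is a nitroalkene placed next to very electron-rich arenes, and A5 is sensitive to acid and moisture. Ring A is a plain phloroglucinol unit that 18 delivers in one operation, and the free hydroxyl of A3 is a differentiation the target does not use.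
- Comparison: structurally it attacks the easiest ring and leaves ring B, ring C and ring E to other chemistry. Mechanistically it is the equal of the chosen plan, since both are pericyclic and both fix the substitution pattern by connectivity. In step economy the chosen plan is better, because one reagent installs ring A and the carbons of ring F together.

Alternative 3: The cut is four C–C bonds of ring F.
- Forward step: irradiation of diazoketone A7 would give an arylketene by Wolff rearrangement. A [2+2] addition to silyloxyalkyne A8, 4π opening of the cyclobutenone, 6π closure onto furan C3 and tautomerisation would give A6, the penta-O-methyl ether of the target with ring F as a mono-silylated resorcinol.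
- In its favour: it uses the same ketene electrocyclisation logic as the chosen key step and is its equal in mechanistic reliability. It needs neither palladium nor silver and avoids the protodecarboxylation risk of step 11, which is a point on which it is better. The 1,3-dioxygenation of ring F is regiospecific.
- Against it here: a diazoketone must be made and irradiated late, on a light-absorbing electron-rich polyaryl ether, which is the least safe operation of all the plans. A7 requires a benzofuran-2-carboxylic acid on ring D, that is furan construction, acid activation and diazo transfer before the key step. A8 is sensitive, and the differentiation of the two ring F hydroxyls is not needed.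
- Comparison: structurally it spends its effort on ring F, a simple phloroglucinol unit like ring A, and leaves the difficult ring B to conventional chemistry. In step economy it needs about five operations (furan, activation, diazoketone, benzannulation, desilylation) against the two of steps 10 and 11.

Key step: step 2

Remark: 1, 2, 10 and 18 are taken as commercial; ring letters are A (3,5-dihydroxyphenyl), B (pentaoxygenated ring), C (dioxin), D (ring carrying dioxin and furan), E (furan), F (terminal dihydroxybenzo ring).

## Steps

Step 1
Reactants: 1 diisopropyl squarate; 2 ethyl vinyl ether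
Product: 5 4-(1-ethoxyethenyl)-2,3-di(propan-2-yloxy)-4-(triethylsilyloxy)cyclobut-2-en-1-one (racemic), via 1-ethoxyvinyllithium 3 (not isolated), via lithium cyclobutenolate 4 (not isolated)
Conditions: 2, t-BuLi, THF, −78 to 0 °C; then 1, THF, −78 °C; then Et3SiCl, −78 to 0 °C; aq NaHCO3
Reagents that add atoms: chlorotriethylsilane, CC[Si](Cl)(CC)CC
Why: α-Lithiation of the vinyl ether gives 3, which adds once to a carbonyl of the symmetrical squarate at −78 °C (known 1,2-addition of organolithiums to squarate esters; the remaining vinylogous ester carbonyl is far less electrophilic), and silylation of alkoxide 4 in the same flask avoids an acidic quench of the enol ether. The new stereocentre is formed as a racemate and disappears in step 2.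

Step 2
Reactants: 5 4-(1-ethoxyethenyl)-2,3-di(propan-2-yloxy)-4-(triethylsilyloxy)cyclobut-2-en-1-one
Product: 8 5-ethoxy-2,3-di(propan-2-yloxy)-4-(triethylsilyloxy)phenol, via (Z)-dienylketene 6 (not isolated), via cyclohexa-2,4-dienone 7 (not isolated)
Conditions: degassed toluene, 110 °C, Ar
Reagents that add atoms: none
Why: Heating should open the cyclobutenone by thermal conrotatory 4π electrocyclic cleavage of the C1–C4 bond; the silyloxy donor on C4 rotates outward (torquoselectivity of donor substituents), so the ethoxyvinyl group turns inward and (Z)-dienylketene 6 has the vinyl group next to the ketene. A thermal disrotatory 6π electrocyclisation then joins the ketene carbon to the vinyl CH2 carbon (one new C–C bond, ring B closed) to give dienone 7, and enolisation gives phenol 8. The closest known reaction type is the Moore cyclisation of 4-alkenyl-4-hydroxy- or 4-silyloxycyclobutenones made from squarate esters. No stereocentre is formed and the single stereocentre of racemic 5 is lost. The substitution pattern of 8 follows from connectivity alone, so the only selectivity needed is the sense of rotation in the ring opening, which the oxygen donor on C4 secures. Because the carbinol oxygen stays silylated, the only free hydroxyl of 8 is the one born from the ketene carbonyl, which tells the two para oxygens apart without a selective alkylation. Exclusion of air, water and acid protects the ketene from hydration and the electron-rich phenol from oxidation.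

Step 3
Reactants: 8 5-ethoxy-2,3-di(propan-2-yloxy)-4-(triethylsilyloxy)phenol
Product: 9 triethyl[6-ethoxy-4-methoxy-2,3-di(propan-2-yloxy)phenoxy]silane
Conditions: MeI, K2CO3, acetone, 40 °C
Reagents that add atoms: iodomethane, CI
Why: Williamson methylation of the only free phenol; methyl is chosen because it must survive BCl3 in step 7, and the silyl ether flanked by two alkoxy groups should not be touched by anhydrous carbonate.

Step 4
Reactants: 10 1-fluoro-3,5-dimethoxybenzene
Product: 12 2-fluoro-4,6-dimethoxybenzaldehyde, via iminium chloride 11 (not isolated)
Conditions: POCl3, DMF, 0 to 60 °C; then aq NaOAc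
Reagents that add atoms: N,N-dimethylformamide, CN(C)C=O; water, O
Why: Vilsmeier–Haack formylation of an activated arene; attack para to one methoxy and ortho to the other (next to the small fluorine) is expected to be preferred over the position between the two methoxy groups, as with other 5-substituted 1,3-dimethoxybenzenes.

Step 5
Reactants: 12 2-fluoro-4,6-dimethoxybenzaldehyde
Product: 13 3-bromo-2-fluoro-4,6-dimethoxybenzaldehyde
Conditions: NBS, MeCN, 0 °C to rt
Reagents that add atoms: N-bromosuccinimide, O=C1CCC(=O)N1Br
Why: Electrophilic bromination should go to the carbon that is ortho to one methoxy and para to the other (between fluorine and methoxy) and not to the more hindered carbon between the two methoxy groups, in line with the 5-bromination of 2,4-dimethoxybenzaldehyde.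

Step 6
Reactants: 9 triethyl[6-ethoxy-4-methoxy-2,3-di(propan-2-yloxy)phenoxy]silane; 13 3-bromo-2-fluoro-4,6-dimethoxybenzaldehyde
Product: 15 3-bromo-2-[6-ethoxy-4-methoxy-2,3-di(propan-2-yloxy)phenoxy]-4,6-dimethoxybenzaldehyde, via caesium aryloxide 14 (not isolated)
Conditions: CsF, DMSO, 100 °C, Ar
Reagents that add atoms: none
Why: Fluoride cleaves the aryl silyl ether to phenoxide 14, which displaces fluoride ortho to the formyl group by SNAr through a Meisenheimer complex stabilised by the formyl group and the adjacent bromine; fluoride-mediated SNAr of aryl silyl ethers with activated aryl fluorides is a known diaryl ether synthesis. Fluorine is the only SNAr leaving group of 13 and bromine is kept for step 8, so the ring B oxygen meta to the C–H ends on the ring D carbon between formyl and bromine.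

Step 7
Reactants: 15 3-bromo-2-[6-ethoxy-4-methoxy-2,3-di(propan-2-yloxy)phenoxy]-4,6-dimethoxybenzaldehyde
Product: 16 3-bromo-2-(6-ethoxy-2,3-dihydroxy-4-methoxyphenoxy)-6-hydroxy-4-methoxybenzaldehyde
Conditions: BCl3, CH2Cl2, −78 to 0 °C; then H2O
Reagents that add atoms: none
Why: BCl3 dealkylation: isopropyl aryl ethers are cleaved much faster than methyl or ethyl ethers, and the methoxy group ortho to the formyl group is cleaved through a six-membered boron chelate, while the methoxy para to formyl and the ring B methyl and ethyl ethers should remain.

Step 8
Reactants: 16 3-bromo-2-(6-ethoxy-2,3-dihydroxy-4-methoxyphenoxy)-6-hydroxy-4-methoxybenzaldehyde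
Product: 17 9-ethoxy-2,6-dihydroxy-4,7-dimethoxydibenzo[b,e][1,4]dioxine-1-carbaldehyde
Conditions: CuI (cat.), picolinic acid, K3PO4, DMSO, 90 °C, high dilution, Ar
Reagents that add atoms: none
Why: Intramolecular Ullmann diaryl ether synthesis with monovalent copper: only the catechol oxygen next to the existing ether can reach the C–Br carbon through a six-membered ring (the other would need a seven-membered ring), so ring size fixes the orientation of ring C. Dilution and exclusion of air suppress intermolecular coupling and catechol oxidation.

Step 9
Reactants: 17 9-ethoxy-2,6-dihydroxy-4,7-dimethoxydibenzo[b,e][1,4]dioxine-1-carbaldehyde; 18 (3,5-dimethoxyphenyl)boronic acid (two molecules are incorporated, one per hydroxyl)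
Product: 19 2,6-bis(3,5-dimethoxyphenoxy)-9-ethoxy-4,7-dimethoxydibenzo[b,e][1,4]dioxine-1-carbaldehyde
Conditions: 18 (4 equiv in all), Cu(OAc)2 (3 equiv), pyridine, 4 Å MS, CH2Cl2, dry air, rt
Reagents that add atoms: (3,5-dimethoxyphenyl)boronic acid (second incorporated equivalent of 18), OB(O)c1cc(OC)cc(OC)c1
Why: Chan–Lam coupling (divalent copper, arylboronic acid, air) should arylate both phenols, one molecule of 18 for each hydroxyl: on ring B the 3,5-dimethoxyphenyl group is ring A, on ring D it is the precursor of ring F, so the two hydroxyls need not be told apart. Doubly ortho-substituted phenols are known substrates and room temperature spares the aldehyde.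

Step 10
Reactants: 19 2,6-bis(3,5-dimethoxyphenoxy)-9-ethoxy-4,7-dimethoxydibenzo[b,e][1,4]dioxine-1-carbaldehyde
Product: 20 2,6-bis(3,5-dimethoxyphenoxy)-9-ethoxy-4,7-dimethoxydibenzo[b,e][1,4]dioxine-1-carboxylic acid
Conditions: NaClO2, NaH2PO4, 2-methyl-2-butene, t-BuOH/THF/H2O, 0 °C to rt
Reagents that add atoms: sodium chlorite, [Na+].[O-]Cl=O
Why: Pinnick oxidation of the aldehyde to the acid; 2-methyl-2-butene removes hypochlorous acid before it can chlorinate the electron-rich rings, and the buffered medium avoids acid-induced cyclisation of the aldehyde onto the neighbouring aryl ether.

Step 11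
Reactants: 20 2,6-bis(3,5-dimethoxyphenoxy)-9-ethoxy-4,7-dimethoxydibenzo[b,e][1,4]dioxine-1-carboxylic acid
Product: 21 hexa-O-methyl mono-O-ethyl ether of the target (ethyl on the ring B oxygen next to the dioxin and ortho to the C–H; methyl on all six other hydroxyl oxygens)
Conditions: Pd(O2CCF3)2 (cat.), Ag2CO3, DMSO/1,4-dioxane, 140 °C
Reagents that add atoms: none
Why: Decarboxylative intramolecular C–H arylation: divalent palladium replaces the carboxyl group of the 2,6-dioxygenated benzoic acid (such acids decarboxylate readily), the arylpalladium activates an ortho C–H of the aryl ether on the neighbouring oxygen through a six-membered palladacycle, and reductive elimination forms the biaryl bond and ring E, Ag2CO3 reoxidising zerovalent palladium. This is the known conversion of 2-aryloxybenzoic acids into dibenzofurans; the two ortho C–H bonds of the 3,5-dimethoxyphenyl ether are equivalent and ring B offers none, so only one product is possible.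

Step 12
Reactants: 21 hexa-O-methyl mono-O-ethyl ether of the target
Product: 22 target CNP0256302.0 (free heptaphenol)
Conditions: BBr3 (excess), CH2Cl2, −78 °C to rt; then H2O, Ar
Reagents that add atoms: none
Why: Exhaustive cleavage of six methyl ethers and one ethyl ether with BBr3 through aryl borates that hydrolyse on work-up; diaryl ether, dioxin and furan C–O bonds are not cleaved by BBr3. Work-up and purification under argon, since the heptaphenol is air-sensitive.

## Compound list

1 | diisopropyl squarate [3,4-di(propan-2-yloxy)cyclobut-3-ene-1,2-dione] | CC(C)OC1=C(OC(C)C)C(=O)C1=O | starting material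
2 | ethyl vinyl ether | C=COCC | starting material
3 | 1-ethoxyvinyllithium | [Li]C(=C)OCC | intermediate (not isolated)
4 | lithium 1-(1-ethoxyethenyl)-4-oxo-2,3-di(propan-2-yloxy)cyclobut-2-en-1-olate (racemic) | [Li+].[O-]C1(C(=C)OCC)C(OC(C)C)=C(OC(C)C)C1=O | intermediate (not isolated)
5 | 4-(1-ethoxyethenyl)-2,3-di(propan-2-yloxy)-4-(triethylsilyloxy)cyclobut-2-en-1-one (racemic) | O=C1C(OC(C)C)=C(OC(C)C)C1(O[Si](CC)(CC)CC)C(=C)OCC | intermediate
6 | (3Z)-5-ethoxy-2,3-di(propan-2-yloxy)-4-(triethylsilyloxy)hexa-1,3,5-trien-1-one | C=C(OCC)/C(O[Si](CC)(CC)CC)=C(OC(C)C)\C(OC(C)C)=C=O | intermediate (not isolated)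
7 | 5-ethoxy-2,3-di(propan-2-yloxy)-4-(triethylsilyloxy)cyclohexa-2,4-dien-1-one | O=C1CC(OCC)=C(O[Si](CC)(CC)CC)C(OC(C)C)=C1OC(C)C | intermediate (not isolated)
8 | 5-ethoxy-2,3-di(propan-2-yloxy)-4-(triethylsilyloxy)phenol | Oc1cc(OCC)c(O[Si](CC)(CC)CC)c(OC(C)C)c1OC(C)C | intermediate
9 | triethyl[6-ethoxy-4-methoxy-2,3-di(propan-2-yloxy)phenoxy]silane | COc1cc(OCC)c(O[Si](CC)(CC)CC)c(OC(C)C)c1OC(C)C | intermediate
10 | 1-fluoro-3,5-dimethoxybenzene | COc1cc(F)cc(OC)c1 | starting material
11 | N-[(2-fluoro-4,6-dimethoxyphenyl)methylidene]-N-methylmethanaminium chloride | C[N+](C)=Cc1c(F)cc(OC)cc1OC.[Cl-] | intermediate (not isolated)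
12 | 2-fluoro-4,6-dimethoxybenzaldehyde | O=Cc1c(F)cc(OC)cc1OC | intermediate
13 | 3-bromo-2-fluoro-4,6-dimethoxybenzaldehyde | O=Cc1c(F)c(Br)c(OC)cc1OC | intermediate
14 | caesium 6-ethoxy-4-methoxy-2,3-di(propan-2-yloxy)phenolate | [Cs+].[O-]c1c(OCC)cc(OC)c(OC(C)C)c1OC(C)C | intermediate (not isolated)
15 | 3-bromo-2-[6-ethoxy-4-methoxy-2,3-di(propan-2-yloxy)phenoxy]-4,6-dimethoxybenzaldehyde | O=Cc1c(Oc2c(OCC)cc(OC)c(OC(C)C)c2OC(C)C)c(Br)c(OC)cc1OC | intermediate
16 | 3-bromo-2-(6-ethoxy-2,3-dihydroxy-4-methoxyphenoxy)-6-hydroxy-4-methoxybenzaldehyde | O=Cc1c(Oc2c(OCC)cc(OC)c(O)c2O)c(Br)c(OC)cc1O | intermediate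
17 | 9-ethoxy-2,6-dihydroxy-4,7-dimethoxydibenzo[b,e][1,4]dioxine-1-carbaldehyde | O=Cc1c(O)cc(OC)c2Oc3c(O)c(OC)cc(OCC)c3Oc12 | intermediate
18 | (3,5-dimethoxyphenyl)boronic acid | OB(O)c1cc(OC)cc(OC)c1 | starting material
19 | 2,6-bis(3,5-dimethoxyphenoxy)-9-ethoxy-4,7-dimethoxydibenzo[b,e][1,4]dioxine-1-carbaldehyde | O=Cc1c(Oc4cc(OC)cc(OC)c4)cc(OC)c2Oc3c(Oc5cc(OC)cc(OC)c5)c(OC)cc(OCC)c3Oc12 | intermediate
20 | 2,6-bis(3,5-dimethoxyphenoxy)-9-ethoxy-4,7-dimethoxydibenzo[b,e][1,4]dioxine-1-carboxylic acid | OC(=O)c1c(Oc4cc(OC)cc(OC)c4)cc(OC)c2Oc3c(Oc5cc(OC)cc(OC)c5)c(OC)cc(OCC)c3Oc12 | intermediate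
21 | hexa-O-methyl mono-O-ethyl ether of the target (ethyl on the ring B oxygen next to the dioxin and ortho to the C–H) | COc1cc(OC)c2c(c1)oc1cc(OC)c3Oc4c(Oc5cc(OC)cc(OC)c5)c(OC)cc(OCC)c4Oc3c12 | intermediate
22 | CNP0256302.0, free heptaphenol (ring A 3,5-dihydroxyphenyl ether on ring B; dibenzodioxin B–C–D; dibenzofuran D–E–F) | Oc1cc(O)cc(Oc2c(O)cc(O)c3c2Oc2c(O)cc4oc5cc(O)cc(O)c5c4c2O3)c1 | target

## Step count and least certain steps

Total: 12 steps. Longest linear sequence: 10 steps (steps 1, 2, 3 and 6 to 12); steps 4 and 5 make compound 13, which joins in step 6.

**Step 2 (key step).** What may go wrong is loss or scrambling of the silyl group during thermolysis, which would erase the differentiation of the two para oxygens. The silyl ether may also open more slowly than the free carbinol, so that hydration or dimerisation of the ketene competes with ring closure, and the product may oxidise in air. The fallback moves the differentiation out of the cyclisation. It sets out from alkoxide 4, which is quenched with pH 7 buffer instead of the silyl chloride to give 4-(1-ethoxyethenyl)-4-hydroxy-2,3-di(propan-2-yloxy)cyclobut-2-en-1-one F1, the classical substrate of this cyclisation. Thermolysis in degassed toluene should give 5-ethoxy-2,3-di(propan-2-yloxy)benzene-1,4-diol F2. One equivalent of K2CO3 and MeI in acetone at 0 °C should methylate the less hindered hydroxyl (one ortho substituent against two), giving 6-ethoxy-4-methoxy-2,3-di(propan-2-yloxy)phenol F3. With Cs2CO3 in DMSO, F3 is deprotonated to 14 and reacts with 13, so the fallback returns to the route at 15.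

**Step 6.** The likely failure is slow substitution: two methoxy groups feed electron density into the formyl group, and both partners are doubly ortho-substituted, so the temperature needed may degrade the aldehyde or the electron-rich phenoxide. The fallback sets out from 13 and changes the activating group to a nitrile, which is smaller, fully conjugated and stable to forcing basic conditions. Hydroxylamine hydrochloride and NaOAc give (E)-3-bromo-2-fluoro-4,6-dimethoxybenzaldehyde oxime F4, and acetic anhydride dehydrates it to 3-bromo-2-fluoro-4,6-dimethoxybenzonitrile F5. CsF-mediated coupling with 9 in DMSO at up to 140 °C should give 3-bromo-2-[6-ethoxy-4-methoxy-2,3-di(propan-2-yloxy)phenoxy]-4,6-dimethoxybenzonitrile F6. Diisobutylaluminium hydride in toluene at −78 °C followed by aqueous acid reduces the nitrile to the aldehyde, returning to the route at 15.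

**Step 9.** The likely failure is incomplete arylation of the ring D hydroxyl, which is hydrogen-bonded to the formyl group and can bind copper as a chelate, so that the mono-arylated compound accumulates or the boronic acid is consumed by homocoupling and protodeboronation. The fallback sets out from 17 and uses metal-free aryl transfer from trivalent iodine, which is not subject to chelation and tolerates crowded phenols. (3,5-Dimethoxyphenyl)(2,4,6-trimethoxyphenyl)iodonium 4-methylbenzenesulfonate F7 is prepared from 1-iodo-3,5-dimethoxybenzene (mCPBA, TsOH, MeCN; then 1,3,5-trimethoxybenzene). Treatment of 17 with at least two equivalents of F7 and K2CO3 in toluene/MeCN at 50 °C should transfer the less electron-rich 3,5-dimethoxyphenyl group to both phenoxides, returning to the route at 19.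

**Step 11.** The likely failure is protodecarboxylation: the electron-rich arylsilver or arylpalladium species is protonated before it activates the C–H bond, which leaves a hydrogen where ring F should be attached. The fallback sets out from 19, bypasses 20, and replaces decarboxylation by oxidative addition. Baeyer–Villiger oxidation of 19 (mCPBA, NaHCO3, CH2Cl2, 0 °C) should give 2,6-bis(3,5-dimethoxyphenoxy)-9-ethoxy-4,7-dimethoxydibenzo[b,e][1,4]dioxin-1-yl formate F8. Methanolysis (K2CO3, MeOH) gives 2,6-bis(3,5-dimethoxyphenoxy)-9-ethoxy-4,7-dimethoxydibenzo[b,e][1,4]dioxin-1-ol F9. Tf2O and pyridine give 2,6-bis(3,5-dimethoxyphenoxy)-9-ethoxy-4,7-dimethoxydibenzo[b,e][1,4]dioxin-1-yl trifluoromethanesulfonate F10. Intramolecular direct arylation of F10 with zerovalent palladium (Pd(OAc)2, PCy3·HBF4, K2CO3, DMA, 120 °C) closes ring E and returns to the route at 21.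

## Further compounds

F1 | step 2 | 4-(1-ethoxyethenyl)-4-hydroxy-2,3-di(propan-2-yloxy)cyclobut-2-en-1-one (racemic) | O=C1C(OC(C)C)=C(OC(C)C)C1(O)C(=C)OCC
F2 | step 2 | 5-ethoxy-2,3-di(propan-2-yloxy)benzene-1,4-diol | Oc1cc(OCC)c(O)c(OC(C)C)c1OC(C)C
F3 | step 2 | 6-ethoxy-4-methoxy-2,3-di(propan-2-yloxy)phenol | Oc1c(OCC)cc(OC)c(OC(C)C)c1OC(C)C
F4 | step 6 | (E)-3-bromo-2-fluoro-4,6-dimethoxybenzaldehyde oxime | O/N=C/c1c(F)c(Br)c(OC)cc1OC
F5 | step 6 | 3-bromo-2-fluoro-4,6-dimethoxybenzonitrile | N#Cc1c(F)c(Br)c(OC)cc1OC
F6 | step 6 | 3-bromo-2-[6-ethoxy-4-methoxy-2,3-di(propan-2-yloxy)phenoxy]-4,6-dimethoxybenzonitrile | N#Cc1c(Oc2c(OCC)cc(OC)c(OC(C)C)c2OC(C)C)c(Br)c(OC)cc1OC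
F7 | step 9 | (3,5-dimethoxyphenyl)(2,4,6-trimethoxyphenyl)iodonium 4-methylbenzenesulfonate | COc1cc(OC)cc(c1)[I+]c1c(OC)cc(OC)cc1OC.Cc1ccc(cc1)S([O-])(=O)=O
F8 | step 11 | 2,6-bis(3,5-dimethoxyphenoxy)-9-ethoxy-4,7-dimethoxydibenzo[b,e][1,4]dioxin-1-yl formate | O=COc1c(Oc4cc(OC)cc(OC)c4)cc(OC)c2Oc3c(Oc5cc(OC)cc(OC)c5)c(OC)cc(OCC)c3Oc12
F9 | step 11 | 2,6-bis(3,5-dimethoxyphenoxy)-9-ethoxy-4,7-dimethoxydibenzo[b,e][1,4]dioxin-1-ol | Oc1c(Oc4cc(OC)cc(OC)c4)cc(OC)c2Oc3c(Oc5cc(OC)cc(OC)c5)c(OC)cc(OCC)c3Oc12
F10 | step 11 | 2,6-bis(3,5-dimethoxyphenoxy)-9-ethoxy-4,7-dimethoxydibenzo[b,e][1,4]dioxin-1-yl trifluoromethanesulfonate | FC(F)(F)S(=O)(=O)Oc1c(Oc4cc(OC)cc(OC)c4)cc(OC)c2Oc3c(Oc5cc(OC)cc(OC)c5)c(OC)cc(OCC)c3Oc12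
A1 | alternative 1 | iodo dibenzodioxin lacking ring F: ring A and ring B as methyl ethers, ring D with methoxy, benzyloxy at the future furan oxygen and iodine at the future biaryl carbon | COc1cc(OC)cc(Oc2c(OC)cc(OC)c3c2Oc2c(OC)cc(OCc4ccccc4)c(I)c2O3)c1
A2 | alternative 1 | tethered precursor of A1: ring B phenol carrying ring A, linked through its oxygen para to the C–H to a ring D 2-iodoaryl 4-chlorobenzenesulfonate | COc1cc(OC)cc(Oc2c(OC)cc(OC)c(O)c2Oc2c(OC)cc(OCc3ccccc3)c(I)c2OS(=O)(=O)c2ccc(Cl)cc2)c1
A3 | alternative 2 | hexa-O-methyl ether of the target with one ring A hydroxyl free | Oc1cc(OC)cc(Oc2c(OC)cc(OC)c3c2Oc2c(OC)cc4oc5cc(OC)cc(OC)c5c4c2O3)c1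
A4 | alternative 2 | (E)-2-nitrovinyl ether of the ring B phenol of the penta-O-methylated core made of rings B to F | O=[N+]([O-])/C=C/Oc1c(OC)cc(OC)c2c1Oc1c(OC)cc3oc4cc(OC)cc(OC)c4c3c1O2
A5 | alternative 2 | 1,3-dimethoxy-1-(trimethylsilyloxy)buta-1,3-diene (ketene acetal geometry not defined) | C=C(OC)C=C(OC)O[Si](C)(C)C
A6 | alternative 3 | penta-O-methyl ether of the target with one ring F hydroxyl free and the other as its triisopropylsilyl ether | COc1cc(OC)cc(Oc2c(OC)cc(OC)c3c2Oc2c(OC)cc4oc5cc(O[Si](C(C)C)(C(C)C)C(C)C)cc(O)c5c4c2O3)c1
A7 | alternative 3 | benzofuran-2-yl diazomethyl ketone carrying rings A to D as methyl ethers | COc1cc(OC)cc(Oc2c(OC)cc(OC)c3c2Oc2c(OC)cc4oc(C(=O)C=[N+]=[N-])cc4c2O3)c1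
A8 | alternative 3 | ethynyloxy(triisopropyl)silane | C#CO[Si](C(C)C)(C(C)C)C(C)C
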